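**Plan**
- Retrosynthesis: the three acids are carried as methyl esters and the 15-carbinol/16-methylene pair goes back to a C16 ketone. Ring D is then cut at C13–C16, C4–C18 is cut, ring B is cut at C6–C8, and last C9–C10 and C5–C6 are cut together.
- The last double cut rests on one feature: quaternary C10 (C20 carboxyl plus the C9–C10 bond) sits next to C5, which carries C6 trans to C9, in a ring A whose C4 can be a ketone. This is the imprint of β-addition and α-alkylation on a 3-carboxycyclohexenone.
- Forward: rings A and C are joined at C10 with the C6–C7 arm placed on C5 (no ring formed), ring B closes (C6–C8), C4 becomes quaternary, ring D closes (C13–C16), C9 is reduced, then C17 and the C15 hydroxyl are installed.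
- Stereochemistry: C10 from the chiral carbene–copper catalyst, C5 from C10, C8 (and epimerisable C6) in the Michael closure under the C20 ester, C4 by methylation anti to that ester, C13 by the geometry of bridging, C9 by hydroxyl-directed hydrogenation, C15 by exo-face hydride delivery to the enone.

Key step: step 3

Assumption: the carbene precursor is the zwitterionic imidazolinium sulfonate (4S,5S)-4,5-diphenyl-1-(2,4,6-trimethylphenyl)-3-(2-sulfonatophenyl)-4,5-dihydro-1H-imidazol-3-ium. Its (S,S) form is taken to deliver the alkenyl group to the face of enone 6 that gives (S)-configured C10 in 10; the enantiomeric salt is used if the sense is the reverse.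
Gibberellane numbering is used throughout. α is the face of the C20 ester, β the face of H-5 and of the C15–C16 bridge. On ring D, endo means pointing toward the C9–C11–C12 bridge and exo means pointing away from it.

Step 1
Reactants: 1 cyclohex-2-en-1-one
Product: 3 2-bromocyclohex-2-en-1-one, via 2,3-dibromocyclohexan-1-one 2 (not isolated)
Conditions: Br2, CH2Cl2, 0 °C; then Et3N, 0 → 25 °C
Reagents that add atoms: bromine, BrBr
Why: Bromination–dehydrobromination: bromine adds across the enone and the amine removes HBr from the α,β-dibromo ketone through its enolate to leave the α-bromo enone.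

Step 2
Reactants: 3 2-bromocyclohex-2-en-1-one; 4 ethylene glycol
Product: 5 6-bromo-1,4-dioxaspiro[4.5]dec-6-ene
Conditions: TsOH·H2O (cat.), benzene, reflux, Dean–Stark trap
Reagents that add atoms: none
Why: Acid-catalysed ketalisation with azeotropic removal of water masks the future C8 ketone so that the vinylic bromide can be metalated.

Step 3
Reactants: 5 6-bromo-1,4-dioxaspiro[4.5]dec-6-ene; 6 methyl 3-oxocyclohex-1-ene-1-carboxylate; 7 methyl bromoacetate
Product: 11 keto diester methyl (1S,2S)-2-(2-methoxy-2-oxoethyl)-3-oxo-1-(1,4-dioxaspiro[4.5]dec-6-en-6-yl)cyclohexane-1-carboxylate, via alkenyllithium 8 (not isolated), via alkenyldimethylalane 9 (not isolated), via dimethylaluminium enolate 10 (not isolated)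
Conditions: 5, t-BuLi (2.0 equiv), Et2O, −78 °C; Me2AlCl, −78 → −30 °C; 6, Cu(OTf)2 (5 mol %), chiral imidazolinium sulfonate (6 mol %), THF, −30 °C; then MeLi (1.0 equiv), HMPA, 7, −78 → 0 °C
Reagents that add atoms: none
Why: The alkenyl group of alane 9 passes to the chiral carbene–copper complex, which adds it to C10 of enone 6 (β to the ketone and made more electrophilic by the C20 ester on the same carbon); the resulting C4–C5 aluminium enolate 10 is converted by MeLi into its more nucleophilic lithium aluminate and C-alkylated at C5 by bromoacetate 7 in an SN2 step. The closest known reaction type is the copper-catalysed enantioselective conjugate addition of sp2-carbon alanes and zinc reagents to β-substituted and β-carboalkoxy cyclic enones with trapping of the enolate by a reactive halide. No ring is closed: the two new bonds, C9–C10 and C5–C6, join three separate pieces and put all five carbons of ring B in place. C10 is set by the carbene ligand on copper (ester ends α), and C5 is set by C10, the electrophile entering anti to the bulky ketal-bearing alkenyl group (H-5 β), which is also the thermodynamically preferred arrangement at this epimerisable centre. The step needs addition at C10 and not C5, transfer of the alkenyl and not a methyl group from aluminium, and C- over O-alkylation; the stronger activation by the ketone, the faster transfer of sp2 ligands from mixed alanes and the soft, reactive α-halo ester secure these in turn.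

Step 4
Reactants: 11 keto diester
Product: 13 enol triflate (C3=C4–OSO2CF3), via potassium enolate 12 (not isolated)
Conditions: KN(SiMe3)2 (1.05 equiv), THF, −78 °C; then PhNTf2, −78 → 0 °C
Reagents that add atoms: N-phenylbis(trifluoromethanesulfonimide), O=S(=O)(N(c1ccccc1)S(=O)(=O)C(F)(F)F)C(F)(F)F
Why: Kinetic deprotonation takes the unhindered C3 methylene and not the tertiary C5–H, and O-sulfonylation gives the enol triflate without touching C5 or C10.

Step 5
Reactants: 13 enol triflate
Product: 14 enoate (C3=C4–CO2Me; ketal intact)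
Conditions: Pd(OAc)2 (5 mol %), PPh3 (10 mol %), CO (1 atm), MeOH, Et3N, DMF, 60 °C
Reagents that add atoms: carbon monoxide, [C-]#[O+]; methanol, CO
Why: Palladium-catalysed methoxycarbonylation (oxidative addition of the vinyl triflate to zerovalent palladium, CO insertion, methanolysis) installs C19 on C4.

Step 6
Reactants: 14 enoate
Product: 15 enone (C8 ketone conjugated with C9=C11)
Conditions: 1 M HCl, THF, 25 °C
Reagents that add atoms: water, O
Why: Acid hydrolysis of the dioxolane frees the C8 ketone; no stereocentre is involved.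

Step 7
Reactants: 15 enone
Product: 16 dienoate (C8=C15H–CO2Me; E/Z mixture)
Conditions: MeO2CCH2SiMe3, LiN(i-Pr)2, THF, −78 °C; then 15, −78 → 25 °C
Reagents that add atoms: methyl 2-(trimethylsilyl)acetate, COC(=O)C[Si](C)(C)C
Why: Peterson olefination: the α-silyl ester enolate adds 1,2 to the C8 ketone at low temperature where a phosphonate anion would be sluggish, and loss of silanolate gives the C8=C15 alkylidene, whose geometry is of no consequence.

Step 8
Reactants: 16 dienoate
Product: 17 tricyclic tetraester (ring B closed; C8 carries β-CH2CO2Me and α-C14; 6β-CO2Me; C9=C11 and C3=C4 kept)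
Conditions: KOt-Bu (0.2 equiv), t-BuOH/THF, 0 → 25 °C
Reagents that add atoms: none
Why: Intramolecular Michael addition (5-exo-trig) of the C7 ester enolate to C8 closes ring B and makes C8 quaternary; the freely rotating C15 acceptor arm, the larger of the two groups left on C8, is expected to avoid the cis-1,3 C20 ester on C10 so that the tied-back ring C methylene C14 ends α, and C6 settles under the alkoxide as the ester trans to C4.

Step 9
Reactants: 17 tricyclic tetraester
Product: 19 tetraester with quaternary C4 (18β-methyl; 19α-CO2Me), via lithium ester enolate 18 (not isolated)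
Conditions: LiBH(s-Bu)3, THF, −78 °C; then MeI, HMPA, −78 → 0 °C
Reagents that add atoms: iodomethane, CI
Why: Reductive alkylation: hydride adds 1,4 to the only enoate (at C3), giving the C4 ester enolate regiospecifically, and on the rigid trans-fused A/B system methyl iodide enters from the β face, opposite the axial C20 ester.

Step 10
Reactants: 19 tetraester
Product: 21 diene (C9=C11–C12=C13), via C12 allylic bromide 20 (not isolated)
Conditions: NBS, AIBN (cat.), PhCF3, 80 °C; then DBU, 80 °C
Reagents that add atoms: none
Why: Wohl–Ziegler bromination can only take the C12 hydrogens (the one allylic CH2 of the C9=C11 alkene), and base-induced elimination of HBr toward C13 gives a 1,3-diene that cannot aromatise because C8 is quaternary.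

Step 11
Reactants: 21 diene
Product: 22 diene acid (C16 carboxylic acid)
Conditions: LiOH (1.5 equiv), THF/H2O, 0 → 25 °C; then dilute HCl
Reagents that add atoms: lithium hydroxide, [Li+].[OH-]
Why: Saponification discriminates on steric grounds: the C16 ester sits on an unbranched CH2, the C7 ester is α-branched and flanked by C8, and the C19 and C20 esters are on quaternary carbons.

Step 12
Reactants: 22 diene acid
Product: 23 Se-phenyl selenoester
Conditions: PhSeSePh, PBu3, CH2Cl2, 25 °C
Reagents that add atoms: diphenyl diselenide, c1ccc(cc1)[Se][Se]c1ccccc1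
Why: The acid is activated as an acyloxyphosphonium species and intercepted by phenylselenolate (selenoester formation) under neutral conditions that spare the diene.

Step 13
Reactants: 23 Se-phenyl selenoester
Product: 24 ene norketone (ring D closed; C16 ketone; C9=C11)
Conditions: Bu3SnH (slow addition), AIBN (cat.), benzene, 80 °C
Reagents that add atoms: none
Why: Acyl radical cyclisation: the C16 acyl radical attacks the diene terminus C13 (5-exo-trig) to give a stabilised allyl radical that takes hydrogen at the less hindered C12; the bridge can only form cis to C15, so C13 follows from C8.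

Step 14
Reactants: 24 ene norketone
Product: 25 ene alcohol (16-hydroxyl endo, on the β face under ring C)
Conditions: NaBH4, MeOH, 0 °C
Reagents that add atoms: none
Why: Borohydride reduction of the bridged ketone from the open exo side places the hydroxyl endo, where it faces the β side of the C9=C11 alkene.

Step 15
Reactants: 25 ene alcohol
Product: 26 saturated alcohol (9β-H)
Conditions: [Ir(cod)(PCy3)(py)]PF6 (10 mol %), H2 (1 atm), CH2Cl2, 25 °C
Reagents that add atoms: none
Why: Hydroxyl-directed homogeneous hydrogenation: the cationic iridium centre binds the 16-hydroxyl and delivers hydrogen to the hindered trisubstituted alkene from that same β face, which sets C9.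

Step 16
Reactants: 26 saturated alcohol
Product: 27 16-norketone
Conditions: Dess–Martin periodinane, NaHCO3, CH2Cl2, 25 °C
Reagents that add atoms: none
Why: Dess–Martin oxidation returns the secondary alcohol to the C16 ketone without affecting the esters.

Step 17
Reactants: 27 16-norketone
Product: 28 16-ene triester (trimethyl gibberell-16-ene-7,19,20-trioate)
Conditions: Ph3PCH3Br, KOt-Bu, THF, 25 → 50 °C
Reagents that add atoms: methyltriphenylphosphonium bromide, C[P+](c1ccccc1)(c1ccccc1)c1ccccc1.[Br-]
Why: Wittig methylenation of the bridged C16 ketone installs C17, and the alkoxide present holds C6 in its more stable configuration (ester trans to C4).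

Step 18
Reactants: 28 16-ene triester
Product: 29 15-exo alcohol (15S)
Conditions: SeO2 (0.3 equiv), t-BuOOH, CH2Cl2, 25 °C
Reagents that add atoms: selenium dioxide, O=[Se]=O; tert-butyl hydroperoxide, CC(C)(C)OO
Why: Allylic hydroxylation by ene reaction at C17 and [2,3]-sigmatropic shift returns oxygen to C15, the only usable allylic position (bridgehead C13–H cannot take part), from the open exo face, giving the epimer of the alcohol that is needed.

Step 19
Reactants: 29 15-exo alcohol
Product: 30 16-en-15-one
Conditions: Dess–Martin periodinane, NaHCO3, CH2Cl2, 0 → 25 °C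
Reagents that add atoms: none
Why: Dess–Martin oxidation of the allylic alcohol gives the α-methylene ketone and erases the C15 configuration.

Step 20
Reactants: 30 16-en-15-one
Product: 31 15-endo alcohol (15R; trimethyl ester of the target)
Conditions: NaBH4, CeCl3·7H2O, MeOH, −40 °C
Reagents that add atoms: none
Why: Luche 1,2-reduction: hydride reaches C15 from the exo side, away from H-9 and the axial hydrogen on C11 that crowd the endo side, so the hydroxyl ends endo (15R) as in the target, without conjugate reduction.

Step 21
Reactants: 31 15-endo alcohol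
Product: 32 target gibberellin (15R)-15-hydroxygibberell-16-ene-7,19,20-trioic acid
Conditions: n-PrSLi (from n-PrSH, n-BuLi), HMPA, 25 → 50 °C; then acidify with cold dilute HCl to pH 3–4 at 0 °C and extract at once
Reagents that add atoms: none
Why: Thiolate cleaves the three methyl esters by SN2 attack at the methyl carbons, which is indifferent to the shielding of the C19 and C20 carbonyls and spares the allylic alcohol and the 16-ene; cold, brief acidification limits lactonisation between the 15-hydroxyl and the C7 acid.

**Compound list**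
1 | cyclohex-2-en-1-one | O=C1C=CCCC1 | starting material
2 | 2,3-dibromocyclohexan-1-one (racemic, trans) | O=C1CCCC(Br)C1Br | intermediate
3 | 2-bromocyclohex-2-en-1-one | O=C1CCCC=C1Br | intermediate
4 | ethylene glycol | OCCO | starting material
5 | 6-bromo-1,4-dioxaspiro[4.5]dec-6-ene | BrC1=CCCCC12OCCO2 | intermediate
6 | methyl 3-oxocyclohex-1-ene-1-carboxylate | COC(=O)C1=CC(=O)CCC1 | starting material
7 | methyl bromoacetate | BrCC(=O)OC | starting material
8 | (1,4-dioxaspiro[4.5]dec-6-en-6-yl)lithium | [Li]C1=CCCCC12OCCO2 | intermediate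
9 | (1,4-dioxaspiro[4.5]dec-6-en-6-yl)dimethylalumane | C[Al](C)C1=CCCCC12OCCO2 | intermediate
10 | dimethylaluminium C4–C5 enolate, methyl (S)-3-[(dimethylalumanyl)oxy]-1-(1,4-dioxaspiro[4.5]dec-6-en-6-yl)cyclohex-2-ene-1-carboxylate | C[Al](C)OC1=C[C@](C(=O)OC)(C2=CCCCC23OCCO3)CCC1 | intermediate
11 | methyl (1S,2S)-2-(2-methoxy-2-oxoethyl)-3-oxo-1-(1,4-dioxaspiro[4.5]dec-6-en-6-yl)cyclohexane-1-carboxylate (C4 ketone; C10 with α-CO2Me and β ring C alkenyl; C5 with β-H and the C6–C7 arm) | O=C1CCC[C@@](C(=O)OC)(C2=CCCCC23OCCO3)[C@@H]1CC(=O)OC | intermediate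
12 | potassium C3–C4 enolate of 11 | [K+].[O-]C1=CCC[C@@](C(=O)OC)(C2=CCCCC23OCCO3)[C@@H]1CC(=O)OC | intermediate
13 | enol triflate of 11 (C3=C4–OSO2CF3) | FC(F)(F)S(=O)(=O)OC1=CCC[C@@](C(=O)OC)(C2=CCCCC23OCCO3)[C@@H]1CC(=O)OC | intermediate
14 | ring A enoate (C3=C4–CO2Me as C19; ketal intact) | COC(=O)C1=CCC[C@@](C(=O)OC)(C2=CCCCC23OCCO3)[C@@H]1CC(=O)OC | intermediate
15 | enone (14 with free C8 ketone conjugated to C9=C11) | COC(=O)C1=CCC[C@@](C(=O)OC)(C2=CCCCC2=O)[C@@H]1CC(=O)OC | intermediate
16 | dienoate (C8=C15H–CO2Me, E/Z mixture) | COC(=O)C1=CCC[C@@](C(=O)OC)(C2=CCCCC2=CC(=O)OC)[C@@H]1CC(=O)OC | intermediate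
17 | tricyclic tetraester (rings A, B, C; C8 with β-CH2CO2Me and α-C14; 6β-CO2Me; 5β-H; 10α-CO2Me; C9=C11; C3=C4–CO2Me) | COC(=O)C[C@]12CCCC=C1[C@]3(C(=O)OC)CCC=C(C(=O)OC)[C@H]3[C@@H]2C(=O)OC | intermediate
18 | lithium C4 ester enolate from 17 | [Li+].COC(=O)C[C@]12CCCC=C1[C@]3(C(=O)OC)CCCC(=C([O-])OC)[C@H]3[C@@H]2C(=O)OC | intermediate
19 | tetraester with quaternary C4 (18β-methyl, 19α-CO2Me) | COC(=O)C[C@]12CCCC=C1[C@]3(C(=O)OC)CCC[C@@](C)(C(=O)OC)[C@H]3[C@@H]2C(=O)OC | intermediate
20 | C12 allylic bromide of 19 (epimers at C12) | COC(=O)C[C@]12CCC(Br)C=C1[C@]3(C(=O)OC)CCC[C@@](C)(C(=O)OC)[C@H]3[C@@H]2C(=O)OC | intermediate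
21 | ring C diene (C9=C11–C12=C13) | COC(=O)C[C@]12CC=CC=C1[C@]3(C(=O)OC)CCC[C@@](C)(C(=O)OC)[C@H]3[C@@H]2C(=O)OC | intermediate
22 | diene acid (C16 CO2H; C7, C19, C20 methyl esters) | OC(=O)C[C@]12CC=CC=C1[C@]3(C(=O)OC)CCC[C@@](C)(C(=O)OC)[C@H]3[C@@H]2C(=O)OC | intermediate
23 | Se-phenyl selenoester of 22 | O=C(C[C@]12CC=CC=C1[C@]3(C(=O)OC)CCC[C@@](C)(C(=O)OC)[C@H]3[C@@H]2C(=O)OC)[Se]c1ccccc1 | intermediate
24 | ene norketone (ring D closed by C13–C16; C16 ketone; C9=C11) | O=C1[C@@H]2CC=C3[C@]4(C(=O)OC)CCC[C@@](C)(C(=O)OC)[C@H]4[C@H](C(=O)OC)[C@]3(C2)C1 | intermediate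
25 | ene alcohol (16-hydroxyl endo; C9=C11) | O[C@@H]1[C@@H]2CC=C3[C@]4(C(=O)OC)CCC[C@@](C)(C(=O)OC)[C@H]4[C@H](C(=O)OC)[C@]3(C2)C1 | intermediate
26 | saturated alcohol (9β-H; 16-hydroxyl endo) | O[C@@H]1[C@@H]2CC[C@H]3[C@]4(C(=O)OC)CCC[C@@](C)(C(=O)OC)[C@H]4[C@H](C(=O)OC)[C@]3(C2)C1 | intermediate
27 | 16-norketone triester | O=C1[C@@H]2CC[C@H]3[C@]4(C(=O)OC)CCC[C@@](C)(C(=O)OC)[C@H]4[C@H](C(=O)OC)[C@]3(C2)C1 | intermediate
28 | 16-ene triester (trimethyl gibberell-16-ene-7,19,20-trioate) | C=C1[C@@H]2CC[C@H]3[C@]4(C(=O)OC)CCC[C@@](C)(C(=O)OC)[C@H]4[C@H](C(=O)OC)[C@]3(C2)C1 | intermediate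
29 | 15-exo alcohol (15S; hydroxyl pointing away from the C9–C11–C12 bridge) | C=C1[C@@H]2CC[C@H]3[C@]4(C(=O)OC)CCC[C@@](C)(C(=O)OC)[C@H]4[C@H](C(=O)OC)[C@]3(C2)[C@H]1O | intermediate
30 | 16-en-15-one triester | C=C1[C@@H]2CC[C@H]3[C@]4(C(=O)OC)CCC[C@@](C)(C(=O)OC)[C@H]4[C@H](C(=O)OC)[C@]3(C2)C1=O | intermediate
31 | 15-endo alcohol (15R; trimethyl ester of the target) | C=C1[C@@H]2CC[C@H]3[C@]4(C(=O)OC)CCC[C@@](C)(C(=O)OC)[C@H]4[C@H](C(=O)OC)[C@]3(C2)[C@@H]1O | intermediate
32 | target gibberellin, (15R)-15-hydroxygibberell-16-ene-7,19,20-trioic acid (15-hydroxyl endo) | C=C1[C@@H]2CC[C@H]3[C@]4(C(=O)O)CCC[C@@](C)(C(=O)O)[C@H]4[C@H](C(=O)O)[C@]3(C2)[C@@H]1O | target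

Total step count: 21
Longest linear sequence: 21 steps (1 to 32); compounds 4, 6 and 7 are bought.

**Steps most likely to fail**

Step 8. The Michael closure may show poor facial selectivity at C8 (the C15 arm ending α), and unproductive γ-deprotonation of the dienoate may compete. The fallback sets C8 by chirality transfer and sets out from 15. Catalytic KOt-Bu in THF at −20 °C should give the intramolecular aldol adduct of the C7 ester enolate and the C8 ketone, the tertiary allylic alcohol F2. Oxidative 1,3-transposition with pyridinium chlorochromate, (C5H5NH)[CrO3Cl], moves the oxygen to C11 and gives the C8=C9 enone F3. Oxazaborolidine-catalysed borane reduction (CBS reduction, catalyst enantiomer chosen for hydride delivery to the α face) gives the 11β-allylic alcohol F4. Johnson–Claisen rearrangement (MeC(OMe)3, cat. EtCO2H, 140 °C) then carries CH2CO2Me suprafacially to the β face of C8 and restores C9=C11. If C6 is obtained as a mixture, NaOMe in MeOH should bring it to the more stable 6β ester, and the sequence comes back to the route at 17.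

Step 3. Transfer of the α-branched alkenyl group to the congested C10 may be slow, enantiofacial control may erode, and proton transfer may outrun C-alkylation of the hindered aluminium enolate. The fallback separates the two bond formations and sets out from 5 and 6. The copper-catalysed addition is run alone and enolate 10 is silylated (Me3SiOSO2CF3, Et3N) to the isolable trimethylsilyl enol ether F1, which fixes the C4–C5 enolate regiochemistry and lets the addition be optimised on its own. F1 is then alkylated regiospecifically with 7 through its ammonium enolate, released by benzyltrimethylammonium fluoride (BnMe3NF) over 4 Å molecular sieves in THF, which spares the C20 ester, coming back to the route at 11.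

Step 10. Radical bromination may be unselective or go too far, and dehydrobromination may be incomplete. The fallback sets out from 19. Allylic oxidation with Rh2(cap)4 (dirhodium tetracaprolactamate) and t-BuOOH should give the 9(11)-en-12-one F5, since hydrogen abstraction is possible only at C12. Kinetic enolisation toward C13 with KN(SiMe3)2 and trapping with PhNTf2 gives the dienyl triflate F6. Palladium-catalysed reduction (Pd(OAc)2, PPh3, HCO2H, Bu3N, DMF, 60 °C) removes the triflate and comes back to the route at diene 21.

**Further compounds**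
F1 | step 3 | trimethylsilyl enol ether, methyl (S)-1-(1,4-dioxaspiro[4.5]dec-6-en-6-yl)-3-[(trimethylsilyl)oxy]cyclohex-2-ene-1-carboxylate | C[Si](C)(C)OC1=C[C@](C(=O)OC)(C2=CCCCC23OCCO3)CCC1
F2 | step 8 | aldol adduct (ring B closed by C6–C8; 8-hydroxyl; C9=C11; C6 and C8 unassigned) | COC(=O)C1=CCC[C@@]2(C(=O)OC)C3=CCCCC3(O)C(C(=O)OC)[C@H]12
F3 | step 8 | transposed enone (C11 ketone; C8=C9) | COC(=O)C1=CCC[C@@]2(C(=O)OC)C3=C(CCCC3=O)C(C(=O)OC)[C@H]12
F4 | step 8 | 11β-allylic alcohol (C8=C9) | COC(=O)C1=CCC[C@@]2(C(=O)OC)C3=C(CCC[C@@H]3O)C(C(=O)OC)[C@H]12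
F5 | step 10 | 9(11)-en-12-one of 19 | COC(=O)C[C@]12CCC(=O)C=C1[C@]3(C(=O)OC)CCC[C@@](C)(C(=O)OC)[C@H]3[C@@H]2C(=O)OC
F6 | step 10 | dienyl triflate (C12–OSO2CF3; C9=C11 and C12=C13) | COC(=O)C[C@]12CC=C(OS(=O)(=O)C(F)(F)F)C=C1[C@]3(C(=O)OC)CCC[C@@](C)(C(=O)OC)[C@H]3[C@@H]2C(=O)OC
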